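The synthesis rests on cutting C4–C4a of ring C. In ring A the carbon that bears O1 (C8a) has only two ortho neighbours: C8, which is blocked by the methoxy group, and C4a. An anion generated at C4a from a C4a–I bond can therefore acylate at one site only, which locks the 8-methoxy (not 6-methoxy) pattern. In one acid-free operation, iodine–magnesium exchange and attack on a tethered methyl ester form C4–C4a and close ring C as a fully protected dihydroflavonol, sparing the 4'-prenyl ether. The precursor is a methyl 3-(2-iodoaryloxy)-2-silyloxy-3-(4-prenyloxyphenyl)propanoate, made from a Darzens glycidate and a 2-iodo-6-methoxyphenol.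

Key step: step 10

Remark on the chemistry: the target has no stereocentre, so there is no enantiomer to select. The two stereocentres of the intermediates are transient, all chiral intermediates are racemic, and one enantiomer is drawn to show the relative configuration.
Abbreviations: SEM = CH2OCH2CH2SiMe3; TBS = SiMe2(t-Bu); prenyl = 3-methylbut-2-en-1-yl. Flavonoid numbering (O1, C2–C4, C4a, C5–C8, C8a) is used for ring atoms.

Step 1
Reactants: 1 2,4,6-trihydroxybenzaldehyde
Product: 2 2-hydroxy-4,6-bis(SEM-oxy)benzaldehyde
Conditions: SEMCl (2.1 equiv), i-Pr2NEt, CH2Cl2, 0 °C → rt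
Reagents that add atoms: 2-(trimethylsilyl)ethoxymethyl chloride (SEMCl), C[Si](C)(C)CCOCCl
Why: Chemoselective O-alkylation (acetal-type phenol protection, SN2 on the chloromethyl ether): the 4-OH and one of the two equivalent ortho OH groups react, while the last ortho OH is held in a hydrogen bond to the formyl oxygen and is left free by a weak amine base and two equivalents of SEMCl.

Step 2
Reactants: 2 2-hydroxy-4,6-bis(SEM-oxy)benzaldehyde
Product: 3 2-(benzyloxy)-4,6-bis(SEM-oxy)benzaldehyde
Conditions: BnBr, K2CO3, DMF, 50 °C
Reagents that add atoms: benzyl bromide, BrCc1ccccc1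
Why: Williamson ether synthesis: carbonate in warm DMF deprotonates the chelated phenol and benzyl bromide caps it, so that this oxygen (the future O1) stays distinguishable from the oxygen introduced in step 3, and the SEM acetals are stable to base.

Step 3
Reactants: 3 2-(benzyloxy)-4,6-bis(SEM-oxy)benzaldehyde
Product: 5 2-(benzyloxy)-4,6-bis(SEM-oxy)phenol, via aryl formate 4 (not isolated)
Conditions: mCPBA, CH2Cl2, 0 °C → rt; aq NaHCO3 wash; cat. K2CO3, MeOH, rt, Ar
Reagents that add atoms: 3-chloroperoxybenzoic acid (mCPBA), O=C(OO)c1cccc(Cl)c1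
Why: Baeyer–Villiger oxidation of an electron-rich benzaldehyde (Dakin-type outcome): in the peracid adduct the 2,4,6-trialkoxyaryl group migrates in preference to hydride to give formate 4, which base-catalysed transesterification with methanol cleaves to the phenol, and neither the acetals nor the benzyl ether react with the peracid.

Step 4
Reactants: 5 2-(benzyloxy)-4,6-bis(SEM-oxy)phenol
Product: 6 1-(benzyloxy)-2-methoxy-3,5-bis(SEM-oxy)benzene
Conditions: MeI, K2CO3, DMF, rt
Reagents that add atoms: iodomethane, CI
Why: Williamson O-methylation of the only free hydroxyl places the methyl group on the oxygen lying between the other two (the future 8-OMe) with no regiochemical choice.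

Step 5
Reactants: 6 1-(benzyloxy)-2-methoxy-3,5-bis(SEM-oxy)benzene
Product: 7 2-methoxy-3,5-bis(SEM-oxy)phenol
Conditions: H2 (1 atm), 10% Pd/C, EtOAc, rt
Reagents that add atoms: none
Why: Catalytic hydrogenolysis of the benzyl aryl ether frees the future O1 selectively, since SEM and methyl ethers are inert to H2/Pd, and it is scheduled before the iodine and the prenyl alkene exist because neither would tolerate it.

Step 6
Reactants: 7 2-methoxy-3,5-bis(SEM-oxy)phenol
Product: 8 2-iodo-6-methoxy-3,5-bis(SEM-oxy)phenol
Conditions: NIS (1.0 equiv), CH2Cl2, −30 → 0 °C, dark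
Reagents that add atoms: N-iodosuccinimide, O=C1CCC(=O)N1I
Why: Electrophilic aromatic iodination: both free ring carbons are activated by three oxygens, but the one ortho to the free OH (future C4a) is flanked by the small hydroxyl, which can also hydrogen-bond to NIS in a non-polar solvent and deliver iodine next to itself, whereas the other (future C6) is wedged between two SEM-oxy groups, one of them buttressed by the methoxy group, so that one equivalent at low temperature should give the 2-iodophenol.

Step 7
Reactants: 9 4-hydroxybenzaldehyde; 10 prenyl bromide (1-bromo-3-methylbut-2-ene)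
Product: 11 4-(prenyloxy)benzaldehyde
Conditions: K2CO3, acetone, reflux
Reagents that add atoms: none
Why: Williamson ether synthesis: the phenoxide oxygen displaces the primary allylic bromide in SN2 fashion, a routine preparation of aryl prenyl ethers.

Step 8
Reactants: 11 4-(prenyloxy)benzaldehyde; 12 methyl chloroacetate
Product: 13 methyl (2R*,3S*)-3-[4-(prenyloxy)phenyl]oxirane-2-carboxylate (racemic trans glycidate)
Conditions: NaOMe, MeOH, −10 °C → rt
Reagents that add atoms: none
Why: Darzens glycidic ester condensation: the chloroacetate enolate adds to the aldehyde and the aldolate closes by internal SN2 displacement of chloride, the two new stereocentres being set relative to each other by the reversible aldol step and the faster closure of the less crowded aldolate, so that the racemic trans epoxide should prevail as is usual for 4-alkoxybenzaldehydes, and any cis isomer is harmless because both centres are erased in step 12.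

Step 9
Reactants: 8 2-iodo-6-methoxy-3,5-bis(SEM-oxy)phenol; 13 racemic trans glycidate
Product: 15 methyl (2R*,3R*)-2-(TBS-oxy)-3-[2-iodo-6-methoxy-3,5-bis(SEM-oxy)phenoxy]-3-[4-(prenyloxy)phenyl]propanoate (racemic erythro), via hydroxy ester 14 (not isolated)
Conditions: Cs2CO3 (20 mol %), DMF, 50 °C; then imidazole, TBSCl, rt → 40 °C
Reagents that add atoms: tert-butyldimethylsilyl chloride, CC(C)(C)[Si](C)(C)Cl
Why: Base-catalysed SN2 opening of an epoxide by a phenoxide followed by silylation: the caesium phenoxide of 8 attacks the benzylic carbon, whose C–O bond is loosened by the para-alkoxyphenyl group while the carbon next to the ester is deactivated, with inversion, so that the trans epoxide gives the erythro hydroxy ester 14 (C2 untouched, C3 inverted), proton transfer from further phenol regenerates the base, and TBSCl/imidazole in the same DMF solution caps the carbinol.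

Step 10
Reactants: 15 racemic erythro iodoaryl silyloxy ester
Product: 17 (2R*,3R*)-3-(TBS-oxy)-8-methoxy-5,7-bis(SEM-oxy)-2-[4-(prenyloxy)phenyl]chroman-4-one (racemic 2,3-trans), via arylmagnesium chloride 16 (not isolated)
Conditions: i-PrMgCl·LiCl (1.1 equiv), THF, −40 → −10 °C; sat. aq NH4Cl
Reagents that add atoms: none
Why: The isopropylmagnesium chloride–LiCl complex attacks the iodine of 15 and transfers magnesium to C4a, because the sp2 carbanion flanked by O1 and by the C5 acetal oxygen is much better stabilised (induction, chelation of Mg) than an isopropyl anion; arylmagnesium 16 then adds to the tethered ester carbonyl and the tetrahedral alkoxide expels methoxide to give the aryl ketone. This is a Parham-type cyclisation (halogen–metal exchange followed by intramolecular acylation), the known way from aryl halides bearing a tethered ester, acid or amide to benzo-fused cyclic ketones, run here with magnesium instead of lithium. Ring C closes in the 6-exo-trig mode, the attacked C=O lying outside the new six-membered ring C4a–C4–C3–C2–O1–C8a. No stereocentre is created: C2 and C3 are carried through unchanged, the erythro ester can place the C2 aryl and C3 silyloxy groups both equatorial in the closing ring and so should give the 2,3-trans flavanone, and any epimerisation is harmless because both centres vanish in step 12. The step needs chemoselectivity for exchange over addition of the alkyl Grignard to the ester and over removal of C3–H, which would expel the aryloxide by E1cB; the two ortho oxygens should make the exchange fast enough at −40 °C, where i-PrMgCl is a poor base and a slow acyl nucleophile, and the bulky OTBS group screens C3–H and the ester against intermolecular attack. Regiochemistry is not in question, since the single C–I bond sits on the only free carbon ortho to C8a, C8 being occupied by OMe.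

Step 11
Reactants: 17 racemic trans 3-(TBS-oxy)flavanone
Product: 18 (2R*,3R*)-3-hydroxy-8-methoxy-5,7-bis(SEM-oxy)-2-[4-(prenyloxy)phenyl]chroman-4-one (racemic trans dihydroflavonol)
Conditions: TBAF/AcOH (1:1), THF, 0 °C → rt
Reagents that add atoms: none
Why: Fluoride-mediated desilylation driven by the strong Si–F bond: the secondary TBS ether next to the ketone is cleaved at or below room temperature, where aryl SEM ethers do not react, and the acetic acid buffer prevents base-induced opening of ring C.

Step 12
Reactants: 18 racemic trans dihydroflavonol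
Product: 20 3-hydroxy-8-methoxy-5,7-bis(SEM-oxy)-4'-(prenyloxy)flavone, via chromane-3,4-dione 19 (not isolated)
Conditions: Dess–Martin periodinane (1.1 equiv), CH2Cl2, 0 °C → rt
Reagents that add atoms: none
Why: Dess–Martin oxidation of the secondary α-ketol gives the 3,4-dione 19, whose acidic C2–H (benzylic, next to C3=O and O1) shifts to oxygen at once because enolisation creates the aromatic 4-pyranone of the flavonol, which removes both stereocentres, while the neutral reagent leaves the prenyl alkene and the acetals alone.

Step 13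
Reactants: 20 3-hydroxy-8-methoxy-5,7-bis(SEM-oxy)-4'-(prenyloxy)flavone
Product: 21 3,5,7-trihydroxy-8-methoxy-4'-(prenyloxy)flavone
Conditions: TBAF (6 equiv), THF, 55 °C, Ar; then AcOH
Reagents that add atoms: none
Why: Fluoride-induced SEM cleavage: attack on silicon triggers β-fragmentation to Me3SiF, ethene and an aryloxymethoxide that loses formaldehyde, which is eased here because O5 and O7 leave as vinylogous carboxylates of the chromone, and the acid-free medium preserves the acid-labile aryl prenyl ether.

Compound list
1 | 2,4,6-trihydroxybenzaldehyde | O=Cc1c(O)cc(O)cc1O | starting material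
2 | 2-hydroxy-4,6-bis(SEM-oxy)benzaldehyde | O=Cc1c(O)cc(OCOCC[Si](C)(C)C)cc1OCOCC[Si](C)(C)C | intermediate
3 | 2-(benzyloxy)-4,6-bis(SEM-oxy)benzaldehyde | O=Cc1c(OCc2ccccc2)cc(OCOCC[Si](C)(C)C)cc1OCOCC[Si](C)(C)C | intermediate
4 | 2-(benzyloxy)-4,6-bis(SEM-oxy)phenyl formate | O=COc1c(OCc2ccccc2)cc(OCOCC[Si](C)(C)C)cc1OCOCC[Si](C)(C)C | intermediate
5 | 2-(benzyloxy)-4,6-bis(SEM-oxy)phenol | Oc1c(OCc2ccccc2)cc(OCOCC[Si](C)(C)C)cc1OCOCC[Si](C)(C)C | intermediate
6 | 1-(benzyloxy)-2-methoxy-3,5-bis(SEM-oxy)benzene | COc1c(OCc2ccccc2)cc(OCOCC[Si](C)(C)C)cc1OCOCC[Si](C)(C)C | intermediate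
7 | 2-methoxy-3,5-bis(SEM-oxy)phenol | COc1c(O)cc(OCOCC[Si](C)(C)C)cc1OCOCC[Si](C)(C)C | intermediate
8 | 2-iodo-6-methoxy-3,5-bis(SEM-oxy)phenol | COc1c(OCOCC[Si](C)(C)C)cc(OCOCC[Si](C)(C)C)c(I)c1O | intermediate
9 | 4-hydroxybenzaldehyde | O=Cc1ccc(O)cc1 | starting material
10 | prenyl bromide | CC(C)=CCBr | starting material
11 | 4-(prenyloxy)benzaldehyde | CC(C)=CCOc1ccc(C=O)cc1 | intermediate
12 | methyl chloroacetate | COC(=O)CCl | starting material
13 | methyl (2R*,3S*)-3-[4-(prenyloxy)phenyl]oxirane-2-carboxylate (racemic trans, one enantiomer drawn) | CC(C)=CCOc1ccc(cc1)[C@H]2[C@@H](O2)C(=O)OC | intermediate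
14 | methyl (2R*,3R*)-2-hydroxy-3-[2-iodo-6-methoxy-3,5-bis(SEM-oxy)phenoxy]-3-[4-(prenyloxy)phenyl]propanoate (racemic erythro, one enantiomer drawn) | COc1c(OCOCC[Si](C)(C)C)cc(OCOCC[Si](C)(C)C)c(I)c1O[C@H](c1ccc(OCC=C(C)C)cc1)[C@@H](O)C(=O)OC | intermediate
15 | methyl (2R*,3R*)-2-(TBS-oxy)-3-[2-iodo-6-methoxy-3,5-bis(SEM-oxy)phenoxy]-3-[4-(prenyloxy)phenyl]propanoate (racemic erythro, one enantiomer drawn) | COc1c(OCOCC[Si](C)(C)C)cc(OCOCC[Si](C)(C)C)c(I)c1O[C@H](c1ccc(OCC=C(C)C)cc1)[C@@H](O[Si](C)(C)C(C)(C)C)C(=O)OC | intermediate
16 | arylmagnesium chloride derived from 15 (MgCl at C4a in place of iodine) | COc1c(OCOCC[Si](C)(C)C)cc(OCOCC[Si](C)(C)C)c([Mg]Cl)c1O[C@H](c1ccc(OCC=C(C)C)cc1)[C@@H](O[Si](C)(C)C(C)(C)C)C(=O)OC | intermediate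
17 | (2R*,3R*)-3-(TBS-oxy)-8-methoxy-5,7-bis(SEM-oxy)-2-[4-(prenyloxy)phenyl]chroman-4-one (racemic trans, one enantiomer drawn) | COc1c(OCOCC[Si](C)(C)C)cc(OCOCC[Si](C)(C)C)c2c1O[C@H](c1ccc(OCC=C(C)C)cc1)[C@@H](O[Si](C)(C)C(C)(C)C)C2=O | intermediate
18 | (2R*,3R*)-3-hydroxy-8-methoxy-5,7-bis(SEM-oxy)-2-[4-(prenyloxy)phenyl]chroman-4-one (racemic trans, one enantiomer drawn) | COc1c(OCOCC[Si](C)(C)C)cc(OCOCC[Si](C)(C)C)c2c1O[C@H](c1ccc(OCC=C(C)C)cc1)[C@@H](O)C2=O | intermediate
19 | 8-methoxy-5,7-bis(SEM-oxy)-2-[4-(prenyloxy)phenyl]chromane-3,4-dione (racemic, one enantiomer drawn) | COc1c(OCOCC[Si](C)(C)C)cc(OCOCC[Si](C)(C)C)c2c1O[C@H](c1ccc(OCC=C(C)C)cc1)C(=O)C2=O | intermediate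
20 | 3-hydroxy-8-methoxy-5,7-bis(SEM-oxy)-4'-(prenyloxy)flavone | COc1c(OCOCC[Si](C)(C)C)cc(OCOCC[Si](C)(C)C)c2c(=O)c(O)c(-c3ccc(OCC=C(C)C)cc3)oc12 | intermediate
21 | 3,5,7-trihydroxy-8-methoxy-4'-(prenyloxy)flavone (achiral) | COc1c(O)cc(O)c2c(=O)c(O)c(-c3ccc(OCC=C(C)C)cc3)oc12 | target

Total step count: 13. Longest linear sequence: 11 (steps 1–6 and 9–13). The two-step glycidate branch (steps 7–8) joins at step 9.

Steps most likely to fail

Step 10 (key step).
- What may go wrong: the exchange on the electron-rich ring may be slower than hoped, so that the alkyl Grignard adds to the ester. Alternatively, C3–H is removed and the aryloxide is lost by β-elimination, or the arylmagnesium is protonated before it cyclises.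
- Fallback: the same bond is made through non-basic organochromium chemistry on an aldehyde instead of an aryl anion on an ester. Setting out from 15, DIBAL-H (CH2Cl2, −78 °C) should stop at (2R*,3R*)-2-(TBS-oxy)-3-[2-iodo-6-methoxy-3,5-bis(SEM-oxy)phenoxy]-3-[4-(prenyloxy)phenyl]propanal F1. An intramolecular Nozaki–Hiyama–Kishi reaction (CrCl2, cat. NiCl2, DMF, rt) should then join C4a to the formyl carbon and give 2,3-trans-3-(TBS-oxy)-8-methoxy-5,7-bis(SEM-oxy)-4'-(prenyloxy)flavan-4-ol F2 (C4 epimers). Dess–Martin oxidation of this benzylic alcohol comes back to the route at 17.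

Step 9.
- What may go wrong: O-alkylation by a phenoxide with two ortho substituents may be slow. This leaves time for C-alkylation at the free ring A carbon, for attack at the carbon next to the ester, or for rearrangement of the sensitive glycidate.
- Fallback: a benzylic alcohol is activated rather than an epoxide. Setting out from 11, aldol addition of the lithium enolate of methyl (tert-butyldimethylsilyloxy)acetate (LDA, THF, −78 °C) should give methyl 2-(TBS-oxy)-3-hydroxy-3-[4-(prenyloxy)phenyl]propanoate F3 (mixture of diastereomers). A Mitsunobu etherification with phenol 8 (PPh3, DIAD, toluene, 0 °C → rt) comes back to the route at 15. The product would be an erythro/threo mixture, which is acceptable because both isomers converge on 20.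

Step 6.
- What may go wrong: poor site selectivity between the two activated ring positions, double iodination, or oxidation of the very electron-rich phenol.
- Fallback: directed ortho-metalation replaces electrophilic substitution. Setting out from 7, carbamoylation (Et2NCOCl, NaH, THF) should give 2-methoxy-3,5-bis(SEM-oxy)phenyl N,N-diethylcarbamate F4. s-BuLi/TMEDA (THF, −78 °C) should lithiate the carbon between the carbamate, the strongest director present, and the neighbouring SEM-oxy group, and iodine should then give 2-iodo-6-methoxy-3,5-bis(SEM-oxy)phenyl N,N-diethylcarbamate F5. Hydrolysis (NaOH, aq EtOH, reflux) comes back to the route at 8.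

Further compounds
F1 | step 10 | (2R*,3R*)-2-(TBS-oxy)-3-[2-iodo-6-methoxy-3,5-bis(SEM-oxy)phenoxy]-3-[4-(prenyloxy)phenyl]propanal (racemic, one enantiomer drawn) | COc1c(OCOCC[Si](C)(C)C)cc(OCOCC[Si](C)(C)C)c(I)c1O[C@H](c1ccc(OCC=C(C)C)cc1)[C@@H](O[Si](C)(C)C(C)(C)C)C=O
F2 | step 10 | 2,3-trans-3-(TBS-oxy)-8-methoxy-5,7-bis(SEM-oxy)-4'-(prenyloxy)flavan-4-ol (racemic, C4 epimers) | COc1c(OCOCC[Si](C)(C)C)cc(OCOCC[Si](C)(C)C)c2c1O[C@H](c1ccc(OCC=C(C)C)cc1)[C@@H](O[Si](C)(C)C(C)(C)C)C2O
F3 | step 9 | methyl 2-(TBS-oxy)-3-hydroxy-3-[4-(prenyloxy)phenyl]propanoate (mixture of diastereomers) | COC(=O)C(O[Si](C)(C)C(C)(C)C)C(O)c1ccc(OCC=C(C)C)cc1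
F4 | step 6 | 2-methoxy-3,5-bis(SEM-oxy)phenyl N,N-diethylcarbamate | CCN(CC)C(=O)Oc1cc(OCOCC[Si](C)(C)C)cc(OCOCC[Si](C)(C)C)c1OC
F5 | step 6 | 2-iodo-6-methoxy-3,5-bis(SEM-oxy)phenyl N,N-diethylcarbamate | CCN(CC)C(=O)Oc1c(I)c(OCOCC[Si](C)(C)C)cc(OCOCC[Si](C)(C)C)c1OC
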